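**Retrosynthetic overview**

1. Numbering: C1 is the bridgehead next to the CMe2 carbon C8; C2–C3–C4 is the enolized diketone bridge of ring A (aroyl on C3); C5 is the other bridgehead; C6, C7 (geranyl) and C8 complete ring B; C9 is the bridging ketone. Late disconnections: C3–aroyl (vinyllithium acylation), the bond between the C7 CH2 arm and the geranyl alkene carbon (B-alkyl Suzuki after exo-face hydroboration of a C7 methylidene), C1–prenyl (bridgehead alkylation), C2=O (allylic oxidation), the two C8 methyl groups (enolate alkylation).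
2. Ring B is traced back to a methoxycyclopropyl ketone (cyclopropane C1–C8–C9, donor OMe on C9, acceptor C7=O on C8): donor–acceptor heterolysis of C8–C9 gives the bicyclo[3.3.1]nonane-7,9-dione.
3. Key disconnection C1–C8 and C8–C9. The feature it rests on: once C8 is detached from C1, ring A plus C9 is a 2,6-dimethoxycyclohexa-2,5-diene in which C5 (prenyl and the C6–C7–C8 arm) and C2 lie on a mirror plane, so the enol ethers C9=C1 and C4=C3 are enantiotopic and a chiral copper carbene at C8 can choose one.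
4. The diazoketone comes from 1,3-dimethoxybenzene by Birch reduction, two alkylations at the future C5 and acylation of diazomethane. Ring order: the six-membered carbocycle (ring A plus C9) from the arene, then cyclopropane and cyclopentanone together in the key step, then ring B when C8–C9 is cleaved.
5. Side fragments: (E)-1-iodo-2,6-dimethylhepta-1,5-diene from 6-methylhept-5-en-2-one, and 3-(silyloxy)benzoyl chloride from 3-hydroxybenzoic acid.

Key step: step 6

Remark 1: the (S,S) ligand is written in step 6 on the assumption that it selects the enol ether leading to the drawn enantiomer; if the sense of induction is opposite, the (R,R) ligand is used and nothing else changes.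
Remark 2: locants and CIP descriptors in all names follow the skeleton numbering above; drawn with C9 on top and ring A in front, C1 is on the right and C5 on the left in every bicyclic compound, and "endo" at C7 means pointing toward ring A.
Remark 3: the target is an enolized β-triketone and is handled as the drawn tautomer (C2 ketone, C4 enol).

**Route**

Step 1
Reactants: 1 1,3-dimethoxybenzene
Product: 2 1,5-dimethoxycyclohexa-1,4-diene
Conditions: Li, liquid NH3, THF, t-BuOH, −78 → −33 °C
Reagents that add atoms: none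
Why: Birch reduction of a 1,3-dialkoxyarene protonates C2 and C5 of the arene, which leaves both methoxy groups on double bonds as the unconjugated bis(enol ether).

Step 2
Reactants: 2 1,5-dimethoxycyclohexa-1,4-diene; 3 1-bromo-3-methylbut-2-ene (prenyl bromide)
Product: 5 1,5-dimethoxy-6-(3-methylbut-2-en-1-yl)cyclohexa-1,4-diene, via 6-lithio-1,5-dimethoxycyclohexa-1,4-diene 4 (not isolated)
Conditions: t-BuLi, THF, −78 °C; then 3, −78 → 0 °C
Reagents that add atoms: none
Why: Lithiation–alkylation, in which t-BuLi removes a proton from the CH2 between the two methoxy-bearing carbons (doubly allylic, lithium held by both oxygens) and the pentadienyl anion is alkylated at that central carbon by the allylic bromide in an SN2 reaction.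

Step 3
Reactants: 5 1,5-dimethoxy-6-(3-methylbut-2-en-1-yl)cyclohexa-1,4-diene; 6 methyl bromoacetate
Product: 8 methyl 2-[2,6-dimethoxy-1-(3-methylbut-2-en-1-yl)cyclohexa-2,5-dien-1-yl]acetate, via tertiary lithio diene 7 (not isolated)
Conditions: t-BuLi, THF, −78 °C; anion added to 6 (excess), −78 °C
Reagents that add atoms: none
Why: A second lithiation at the same, now tertiary, doubly allylic carbon and SN2 alkylation by the α-bromo ester (inverse addition to suppress proton transfer) creates the quaternary carbon C5, which is not yet stereogenic because the ring is mirror-symmetric.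

Step 4
Reactants: 8 methyl 2-[2,6-dimethoxy-1-(3-methylbut-2-en-1-yl)cyclohexa-2,5-dien-1-yl]acetate
Product: 9 potassium 2-[2,6-dimethoxy-1-(3-methylbut-2-en-1-yl)cyclohexa-2,5-dien-1-yl]acetate
Conditions: KOSiMe3, THF, 25 °C; evaporation, salt used crude
Reagents that add atoms: potassium trimethylsilanolate C[Si](C)(C)[O-].[K+]
Why: Anhydrous ester cleavage by a silanolate gives the carboxylate salt directly, so no acidification, which the two enol ethers would not survive, is needed.

Step 5
Reactants: 9 potassium 2-[2,6-dimethoxy-1-(3-methylbut-2-en-1-yl)cyclohexa-2,5-dien-1-yl]acetate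
Product: 11 1-diazo-3-[2,6-dimethoxy-1-(3-methylbut-2-en-1-yl)cyclohexa-2,5-dien-1-yl]propan-2-one, via isobutyl carbonic mixed anhydride 10 (not isolated)
Conditions: i-BuOCOCl, N-methylmorpholine (cat.), THF, −15 °C; then CH2N2, Et2O, 0 → 25 °C
Reagents that add atoms: diazomethane C=[N+]=[N-]
Why: The carboxylate is activated as a mixed carbonic anhydride and acylates diazomethane (first stage of the Arndt–Eistert sequence) under neutral conditions that leave the enol ethers and the prenyl group untouched.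

Step 6
Reactants: 11 1-diazo-3-[2,6-dimethoxy-1-(3-methylbut-2-en-1-yl)cyclohexa-2,5-dien-1-yl]propan-2-one
Product: 12 (1S,5S,8R,9R)-4,9-dimethoxy-5-(3-methylbut-2-en-1-yl)-8,9-cyclobicyclo[3.3.1]non-3-en-7-one (tricyclic methoxycyclopropyl ketone)
Conditions: CuOTf (monovalent copper, charged as (CuOTf)2·C6H6, 10 mol% Cu), 2,2'-isopropylidenebis[(4S)-4-tert-butyl-2-oxazoline] (15 mol%), toluene, 25 °C, slow addition of 11
Reagents that add atoms: none
Why: The copper catalyst takes up the diazo carbon, dinitrogen leaves, and the electrophilic copper carbene at C8 adds across one C=C(OMe) unit in a concerted but asynchronous [2+1] step, bonding to the nucleophilic carbon C1 ahead of C9. The closest known reaction type is the catalytic asymmetric intramolecular cyclopropanation of α-diazoketones tethered to 1,5-dimethoxycyclohexa-1,4-dienes with monovalent copper and bis(oxazoline) ligands. The cyclopropane (C1, C8, C9) closes by the [2+1] addition itself, and the cyclopentanone (C5, C6, C7, C8, C9) closes through the C8–C9 bond in a 5-exo sense with respect to the C9=C1 double bond, the three-atom tether reaching no other mode. C5 becomes stereogenic through the choice between the two enantiotopic enol ethers, made by the tert-butyl groups of the twofold-symmetric ligand on copper, and C1, C8 and C9 follow from it because the short tether permits only the cis-fused, suprafacial adduct. The step needs enantiotopic-group selection, supplied by the ligand, and chemoselectivity over the prenyl double bond and the methoxy oxygens, supplied by the five-membered ring size and the higher nucleophilicity of the enol ether, while slow addition keeps carbene dimerisation down.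

Step 7
Reactants: 12 (1S,5S,8R,9R)-4,9-dimethoxy-5-(3-methylbut-2-en-1-yl)-8,9-cyclobicyclo[3.3.1]non-3-en-7-one
Product: 15 (1S,5S)-4-methoxy-5-(3-methylbut-2-en-1-yl)bicyclo[3.3.1]non-3-ene-7,9-dione, via O-methyl oxocarbenium triflate 13 (not isolated), via trimethylsilyl enol ether 14 (not isolated)
Conditions: TMSOTf (1.2 equiv), 2,6-di-tert-butylpyridine, CH2Cl2, −78 °C; aq. NaHCO3, 0 °C; then K2CO3 (cat.), MeOH, 0 °C
Reagents that add atoms: water O
Why: Lewis-acid-promoted heterolysis of a vicinal donor–acceptor cyclopropane, in which silylation of the C7 carbonyl oxygen pulls and the C9 methoxy group pushes so that only C8–C9 breaks and C1–C8 stays, and the O-methyl oxocarbenium ion is hydrolysed to the C9 ketone in the bicarbonate quench without exposing the C3=C4 enol ether or the prenyl group to aqueous acid, C1 and C5 being untouched.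

Step 8
Reactants: 15 (1S,5S)-4-methoxy-5-(3-methylbut-2-en-1-yl)bicyclo[3.3.1]non-3-ene-7,9-dione
Product: 17 (1S,5S)-4-methoxy-8-methyl-5-(3-methylbut-2-en-1-yl)bicyclo[3.3.1]non-3-ene-7,9-dione (both C8 epimers), via C8 lithium enolate 16 (not isolated)
Conditions: LDA (1.05 equiv), THF, −78 °C; MeI, −78 → −30 °C
Reagents that add atoms: iodomethane CI
Why: Kinetic enolate alkylation, in which LDA deprotonates C8 rather than C6 because C6 is neopentyl (next to the quaternary C5) and C9 cannot enolise (bridgeheads), the C8 configuration of the product being irrelevant.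

Step 9
Reactants: 17 (1S,5S)-4-methoxy-8-methyl-5-(3-methylbut-2-en-1-yl)bicyclo[3.3.1]non-3-ene-7,9-dione
Product: 19 (1S,5S)-4-methoxy-8,8-dimethyl-5-(3-methylbut-2-en-1-yl)bicyclo[3.3.1]non-3-ene-7,9-dione, via C8 potassium enolate 18 (not isolated)
Conditions: KOtBu (1.2 equiv), t-BuOH/THF, 0 °C; MeI (1.5 equiv)
Reagents that add atoms: iodomethane CI
Why: Thermodynamic enolate alkylation, in which the tetrasubstituted C7=C8 enolate is favoured under equilibrating conditions and the alternative C6 enolate carbon is shielded by C5, so the second methyl group should enter at C8 and erase that stereocenter.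

Step 10
Reactants: 19 (1S,5S)-4-methoxy-8,8-dimethyl-5-(3-methylbut-2-en-1-yl)bicyclo[3.3.1]non-3-ene-7,9-dione
Product: 20 (1R,5S)-4-methoxy-8,8-dimethyl-5-(3-methylbut-2-en-1-yl)bicyclo[3.3.1]non-3-ene-2,7,9-trione
Conditions: Rh2(cap)4 (dirhodium tetracaprolactamate, 1 mol%), t-BuOOH (70% in water, 5 equiv), K2CO3, CH2Cl2, 25 °C
Reagents that add atoms: tert-butyl hydroperoxide CC(C)(C)OO
Why: Radical allylic C–H oxidation by tert-butylperoxyl radicals, in which the C2 hydrogens are the most easily abstracted because the radical is delocalised over the electron-rich C3=C4 enol ether and the C2 peroxide collapses (Kornblum–DeLaMare) to the ketone of a vinylogous ester, the prenyl allylic positions being less activated.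

Step 11
Reactants: 20 (1R,5S)-4-methoxy-8,8-dimethyl-5-(3-methylbut-2-en-1-yl)bicyclo[3.3.1]non-3-ene-2,7,9-trione
Product: 21 (1S,5S)-4-methoxy-8,8-dimethyl-5-(3-methylbut-2-en-1-yl)-3-(trimethylsilyl)-7-(trimethylsilyloxy)bicyclo[3.3.1]nona-3,6-diene-2,9-dione
Conditions: LiTMP (2.2 equiv), TMSCl (5 equiv, present from the start), THF, −78 °C; non-aqueous work-up, used crude
Reagents that add atoms: chlorotrimethylsilane C[Si](C)(C)Cl
Why: In situ quench silylation, in which LiTMP coexists with the silyl chloride at −78 °C, the C7 enolate (C6 is the only enolisable carbon) is trapped on oxygen and the kinetically most acidic vinyl C3–H is replaced by silicon, so the C7 ketone is masked and C3 is blocked before the slower bridgehead metalation.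

Step 12
Reactants: 21 (1S,5S)-4-methoxy-8,8-dimethyl-5-(3-methylbut-2-en-1-yl)-3-(trimethylsilyl)-7-(trimethylsilyloxy)bicyclo[3.3.1]nona-3,6-diene-2,9-dione; 3 1-bromo-3-methylbut-2-ene
Product: 23 (1S,5S)-4-methoxy-8,8-dimethyl-1,5-bis(3-methylbut-2-en-1-yl)-3-(trimethylsilyl)-7-(trimethylsilyloxy)bicyclo[3.3.1]nona-3,6-diene-2,9-dione, via C1 bridgehead lithium species 22 (not isolated)
Conditions: LDA (3 equiv), THF, −78 → −40 °C; 3 (5 equiv), −78 → 0 °C
Reagents that add atoms: none
Why: Bridgehead lithiation–alkylation of a bicyclic vinylogous ester, in which LDA, with C3 and C6 blocked, removes C1–H between the C2 and C9 carbonyls and the pyramidal carbanion attacks prenyl bromide in an SN2 reaction, the bicyclic frame fixing the C1 configuration (retention).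

Step 13
Reactants: 23 (1S,5S)-4-methoxy-8,8-dimethyl-1,5-bis(3-methylbut-2-en-1-yl)-3-(trimethylsilyl)-7-(trimethylsilyloxy)bicyclo[3.3.1]nona-3,6-diene-2,9-dione
Product: 24 (1R,5S)-4-methoxy-8,8-dimethyl-1,5-bis(3-methylbut-2-en-1-yl)bicyclo[3.3.1]non-3-ene-2,7,9-trione
Conditions: TBAF (3 equiv), wet THF, 0 °C
Reagents that add atoms: none
Why: Fluoride cleaves the O–Si bond of the enol ether and the C3–Si bond of the α-silyl enone (protodesilylation), returning the C7 ketone and C3–H without touching the methyl vinylogous ester.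

Step 14
Reactants: 24 (1R,5S)-4-methoxy-8,8-dimethyl-1,5-bis(3-methylbut-2-en-1-yl)bicyclo[3.3.1]non-3-ene-2,7,9-trione
Product: 25 (1R,5S)-4-methoxy-8,8-dimethyl-7-methylidene-1,5-bis(3-methylbut-2-en-1-yl)bicyclo[3.3.1]non-3-ene-2,9-dione
Conditions: Ph3PCH3Br, KOtBu, THF, 0 → 45 °C
Reagents that add atoms: methyltriphenylphosphonium bromide C[P+](c1ccccc1)(c1ccccc1)c1ccccc1.[Br-]
Why: Wittig methylenation should be chemoselective for C7, since C9 now lies between two quaternary bridgeheads and C2 is a deactivated vinylogous ester carbonyl.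

Step 15
Reactants: 26 6-methylhept-5-en-2-one
Product: 30 6-methylhept-5-en-1-yne, via lithium enolate 27 (not isolated), via diethyl enol phosphate 28 (not isolated), via lithium acetylide 29 (not isolated)
Conditions: LDA (1.05 equiv), THF, −78 °C; ClP(O)(OEt)2, −78 → 25 °C; LDA (2.3 equiv), −78 → 25 °C; H2O
Reagents that add atoms: none
Why: The kinetic methyl-side enolate is trapped as the enol phosphate and eliminated with excess LDA to the terminal alkyne (enol phosphate elimination), the trisubstituted alkene being inert.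

Step 16
Reactants: 30 6-methylhept-5-en-1-yne
Product: 32 (E)-1-iodo-2,6-dimethylhepta-1,5-diene, via alkenyldimethylalane 31 (not isolated)
Conditions: Me3Al (2 equiv), Cp2ZrCl2 (zirconocene dichloride, 20 mol%), CH2Cl2, 25 °C; then I2, THF, −30 → 0 °C
Reagents that add atoms: trimethylaluminium C[Al](C)C; iodine II
Why: Zirconium-catalysed carboalumination (Negishi) adds methyl and aluminium syn across the alkyne with aluminium at the terminus, and iodinolysis with retention gives the E-alkenyl iodide.

Step 17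
Reactants: 25 (1R,5S)-4-methoxy-8,8-dimethyl-7-methylidene-1,5-bis(3-methylbut-2-en-1-yl)bicyclo[3.3.1]non-3-ene-2,9-dione; 32 (E)-1-iodo-2,6-dimethylhepta-1,5-diene
Product: 34 (1R,5S,7S)-7-[(2E)-3,7-dimethylocta-2,6-dien-1-yl]-4-methoxy-8,8-dimethyl-1,5-bis(3-methylbut-2-en-1-yl)bicyclo[3.3.1]non-3-ene-2,9-dione, via B-alkyl-9-BBN 33 (not isolated)
Conditions: 9-BBN dimer (1.5 equiv B–H), THF, 25 → 50 °C; then 32, PdCl2(dppf) (divalent palladium precatalyst, 10 mol%), AsPh3, Cs2CO3, DMF/THF/H2O, 25 °C
Reagents that add atoms: none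
Why: 9-BBN hydroborates the 1,1-disubstituted exocyclic alkene much faster than the trisubstituted prenyl alkenes or the hindered, deactivated carbonyl groups, placing boron on the terminal carbon and hydrogen on C7 from the exo face (the endo face is covered by ring A), which leaves the CH2 arm endo and sets C7 as S, and the B-alkyl Suzuki–Miyaura coupling then joins this carbon to the alkenyl iodide with retention of the E geometry.

Step 18
Reactants: 35 3-hydroxybenzoic acid
Product: 36 tert-butyldimethylsilyl 3-(tert-butyldimethylsilyloxy)benzoate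
Conditions: TBSCl (2.3 equiv), imidazole, DMF, 25 °C
Reagents that add atoms: tert-butyldimethylsilyl chloride CC(C)(C)[Si](C)(C)Cl
Why: Silylation of both the phenol and the acid, the silyl ester being the handle for neutral acid chloride formation.

Step 19
Reactants: 36 tert-butyldimethylsilyl 3-(tert-butyldimethylsilyloxy)benzoate
Product: 37 3-(tert-butyldimethylsilyloxy)benzoyl chloride
Conditions: (COCl)2 (1.2 equiv), DMF (cat.), CH2Cl2, 0 → 25 °C
Reagents that add atoms: oxalyl chloride ClC(=O)C(Cl)=O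
Why: Oxalyl chloride with catalytic DMF (Vilsmeier-type activation) converts the silyl ester directly into the acid chloride with loss of the silyl chloride and without HCl, so the aryl silyl ether survives.

Step 20
Reactants: 34 (1R,5S,7S)-7-[(2E)-3,7-dimethylocta-2,6-dien-1-yl]-4-methoxy-8,8-dimethyl-1,5-bis(3-methylbut-2-en-1-yl)bicyclo[3.3.1]non-3-ene-2,9-dione; 37 3-(tert-butyldimethylsilyloxy)benzoyl chloride
Product: 39 (1S,5S,7S)-3-[3-(tert-butyldimethylsilyloxy)benzoyl]-7-[(2E)-3,7-dimethylocta-2,6-dien-1-yl]-4-methoxy-8,8-dimethyl-1,5-bis(3-methylbut-2-en-1-yl)bicyclo[3.3.1]non-3-ene-2,9-dione, via C3 vinyllithium 38 (not isolated)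
Conditions: LiTMP (1.5 equiv), THF, −78 °C; 37 (2 equiv), −78 → −40 °C
Reagents that add atoms: none
Why: Lithiation–acylation, in which LiTMP removes the vinyl C3–H of the β-methoxy enone (the only acidic hydrogen left, both bridgeheads being quaternary) and the vinyllithium is acylated by the aroyl chloride.

Step 21
Reactants: 39 (1S,5S,7S)-3-[3-(tert-butyldimethylsilyloxy)benzoyl]-7-[(2E)-3,7-dimethylocta-2,6-dien-1-yl]-4-methoxy-8,8-dimethyl-1,5-bis(3-methylbut-2-en-1-yl)bicyclo[3.3.1]non-3-ene-2,9-dione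
Product: 40 (1S,5S,7S)-7-[(2E)-3,7-dimethylocta-2,6-dien-1-yl]-4-hydroxy-3-(3-hydroxybenzoyl)-8,8-dimethyl-1,5-bis(3-methylbut-2-en-1-yl)bicyclo[3.3.1]non-3-ene-2,9-dione (CNP0290731.1)
Conditions: LiOH (10 equiv), dioxane/H2O, 90 °C; then 1 M HCl to pH 3
Reagents that add atoms: lithium hydroxide [Li+].[OH-]
Why: Hydroxide adds to C4 of the vinylogous ester and expels methoxide (addition–elimination) and cleaves the aryl silyl ether at silicon, and acidification gives the enolised triketone with no stereocenter touched.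

**Compound list**

1 | 1,3-dimethoxybenzene | COc1cccc(OC)c1 | starting material
2 | 1,5-dimethoxycyclohexa-1,4-diene | COC1=CCC=C(OC)C1 | intermediate
3 | 1-bromo-3-methylbut-2-ene (prenyl bromide) | CC(C)=CCBr | starting material
4 | 6-lithio-1,5-dimethoxycyclohexa-1,4-diene | [Li]C1C(OC)=CCC=C1OC | intermediate
5 | 1,5-dimethoxy-6-(3-methylbut-2-en-1-yl)cyclohexa-1,4-diene | COC1=CCC=C(OC)C1CC=C(C)C | intermediate
6 | methyl bromoacetate | COC(=O)CBr | starting material
7 | 6-lithio-1,5-dimethoxy-6-(3-methylbut-2-en-1-yl)cyclohexa-1,4-diene | [Li]C1(CC=C(C)C)C(OC)=CCC=C1OC | intermediate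
8 | methyl 2-[2,6-dimethoxy-1-(3-methylbut-2-en-1-yl)cyclohexa-2,5-dien-1-yl]acetate | COC(=O)CC1(CC=C(C)C)C(OC)=CCC=C1OC | intermediate
9 | potassium 2-[2,6-dimethoxy-1-(3-methylbut-2-en-1-yl)cyclohexa-2,5-dien-1-yl]acetate | [K+].[O-]C(=O)CC1(CC=C(C)C)C(OC)=CCC=C1OC | intermediate
10 | 2-[2,6-dimethoxy-1-(3-methylbut-2-en-1-yl)cyclohexa-2,5-dien-1-yl]acetic isobutyl carbonic anhydride | CC(C)COC(=O)OC(=O)CC1(CC=C(C)C)C(OC)=CCC=C1OC | intermediate
11 | 1-diazo-3-[2,6-dimethoxy-1-(3-methylbut-2-en-1-yl)cyclohexa-2,5-dien-1-yl]propan-2-one | COC1=CCC=C(OC)C1(CC=C(C)C)CC(=O)C=[N+]=[N-] | intermediate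
12 | (1S,5S,8R,9R)-4,9-dimethoxy-5-(3-methylbut-2-en-1-yl)-8,9-cyclobicyclo[3.3.1]non-3-en-7-one (cyclopropane C1–C8–C9 cis-fused to the cyclopentanone C5–C6–C7–C8–C9) | COC1=CC[C@H]2[C@H]3C(=O)C[C@]1(CC=C(C)C)[C@@]23OC | intermediate
13 | (1S,5S)-4-methoxy-5-(3-methylbut-2-en-1-yl)-7-(trimethylsilyloxy)bicyclo[3.3.1]nona-3,6-dien-9-ylidene(methyl)oxonium triflate | COC1=CC[C@H]2C=C(O[Si](C)(C)C)C[C@]1(CC=C(C)C)C2=[O+]C.[O-]S(=O)(=O)C(F)(F)F | intermediate
14 | (1S,5S)-4-methoxy-5-(3-methylbut-2-en-1-yl)-7-(trimethylsilyloxy)bicyclo[3.3.1]nona-3,7-dien-9-one (enol ether double bond C7=C8) | COC1=CC[C@H]2C=C(O[Si](C)(C)C)C[C@]1(CC=C(C)C)C2=O | intermediate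
15 | (1S,5S)-4-methoxy-5-(3-methylbut-2-en-1-yl)bicyclo[3.3.1]non-3-ene-7,9-dione | COC1=CC[C@H]2CC(=O)C[C@]1(CC=C(C)C)C2=O | intermediate
16 | lithium C7=C8 enolate of 15 | COC1=CC[C@H]2C=C([O-])C[C@]1(CC=C(C)C)C2=O.[Li+] | intermediate
17 | (1S,5S)-4-methoxy-8-methyl-5-(3-methylbut-2-en-1-yl)bicyclo[3.3.1]non-3-ene-7,9-dione (both C8 epimers) | COC1=CC[C@H]2C(C)C(=O)C[C@]1(CC=C(C)C)C2=O | intermediate
18 | potassium C7=C8 enolate of 17 | COC1=CC[C@H]2C(C)=C([O-])C[C@]1(CC=C(C)C)C2=O.[K+] | intermediate
19 | (1S,5S)-4-methoxy-8,8-dimethyl-5-(3-methylbut-2-en-1-yl)bicyclo[3.3.1]non-3-ene-7,9-dione | COC1=CC[C@H]2C(C)(C)C(=O)C[C@]1(CC=C(C)C)C2=O | intermediate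
20 | (1R,5S)-4-methoxy-8,8-dimethyl-5-(3-methylbut-2-en-1-yl)bicyclo[3.3.1]non-3-ene-2,7,9-trione | COC1=CC(=O)[C@H]2C(C)(C)C(=O)C[C@]1(CC=C(C)C)C2=O | intermediate
21 | (1S,5S)-4-methoxy-8,8-dimethyl-5-(3-methylbut-2-en-1-yl)-3-(trimethylsilyl)-7-(trimethylsilyloxy)bicyclo[3.3.1]nona-3,6-diene-2,9-dione | COC1=C([Si](C)(C)C)C(=O)[C@H]2C(C)(C)C(O[Si](C)(C)C)=C[C@]1(CC=C(C)C)C2=O | intermediate
22 | C1-lithio derivative of 21 (1S,5S) | COC1=C([Si](C)(C)C)C(=O)[C@@]2([Li])C(C)(C)C(O[Si](C)(C)C)=C[C@]1(CC=C(C)C)C2=O | intermediate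
23 | (1S,5S)-4-methoxy-8,8-dimethyl-1,5-bis(3-methylbut-2-en-1-yl)-3-(trimethylsilyl)-7-(trimethylsilyloxy)bicyclo[3.3.1]nona-3,6-diene-2,9-dione | COC1=C([Si](C)(C)C)C(=O)[C@@]2(CC=C(C)C)C(C)(C)C(O[Si](C)(C)C)=C[C@]1(CC=C(C)C)C2=O | intermediate
24 | (1R,5S)-4-methoxy-8,8-dimethyl-1,5-bis(3-methylbut-2-en-1-yl)bicyclo[3.3.1]non-3-ene-2,7,9-trione | COC1=CC(=O)[C@@]2(CC=C(C)C)C(C)(C)C(=O)C[C@]1(CC=C(C)C)C2=O | intermediate
25 | (1R,5S)-4-methoxy-8,8-dimethyl-7-methylidene-1,5-bis(3-methylbut-2-en-1-yl)bicyclo[3.3.1]non-3-ene-2,9-dione | COC1=CC(=O)[C@@]2(CC=C(C)C)C(C)(C)C(=C)C[C@]1(CC=C(C)C)C2=O | intermediate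
26 | 6-methylhept-5-en-2-one | CC(=O)CCC=C(C)C | starting material
27 | lithium 6-methylhepta-1,5-dien-2-olate | C=C([O-])CCC=C(C)C.[Li+] | intermediate
28 | diethyl 6-methylhepta-1,5-dien-2-yl phosphate | C=C(OP(=O)(OCC)OCC)CCC=C(C)C | intermediate
29 | lithium 6-methylhept-5-en-1-yn-1-ide | [Li]C#CCCC=C(C)C | intermediate
30 | 6-methylhept-5-en-1-yne | C#CCCC=C(C)C | intermediate
31 | [(1E)-2,6-dimethylhepta-1,5-dien-1-yl]dimethylalane | C[Al](C)/C=C(\C)CCC=C(C)C | intermediate
32 | (E)-1-iodo-2,6-dimethylhepta-1,5-diene | I/C=C(\C)CCC=C(C)C | intermediate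
33 | (1R,5S,7S)-7-[(9-borabicyclo[3.3.1]nonan-9-yl)methyl]-4-methoxy-8,8-dimethyl-1,5-bis(3-methylbut-2-en-1-yl)bicyclo[3.3.1]non-3-ene-2,9-dione (CH2B arm endo) | COC1=CC(=O)[C@@]2(CC=C(C)C)C(C)(C)[C@@H](CB3C4CCCC3CCC4)C[C@]1(CC=C(C)C)C2=O | intermediate
34 | (1R,5S,7S)-7-[(2E)-3,7-dimethylocta-2,6-dien-1-yl]-4-methoxy-8,8-dimethyl-1,5-bis(3-methylbut-2-en-1-yl)bicyclo[3.3.1]non-3-ene-2,9-dione (geranyl endo) | COC1=CC(=O)[C@@]2(CC=C(C)C)C(C)(C)[C@@H](C/C=C(\C)CCC=C(C)C)C[C@]1(CC=C(C)C)C2=O | intermediate
35 | 3-hydroxybenzoic acid | OC(=O)c1cccc(O)c1 | starting material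
36 | tert-butyldimethylsilyl 3-(tert-butyldimethylsilyloxy)benzoate | CC(C)(C)[Si](C)(C)OC(=O)c1cccc(O[Si](C)(C)C(C)(C)C)c1 | intermediate
37 | 3-(tert-butyldimethylsilyloxy)benzoyl chloride | ClC(=O)c1cccc(O[Si](C)(C)C(C)(C)C)c1 | intermediate
38 | C3-lithio derivative of 34 (1R,5S,7S) | COC1=C([Li])C(=O)[C@@]2(CC=C(C)C)C(C)(C)[C@@H](C/C=C(\C)CCC=C(C)C)C[C@]1(CC=C(C)C)C2=O | intermediate
39 | (1S,5S,7S)-3-[3-(tert-butyldimethylsilyloxy)benzoyl]-7-[(2E)-3,7-dimethylocta-2,6-dien-1-yl]-4-methoxy-8,8-dimethyl-1,5-bis(3-methylbut-2-en-1-yl)bicyclo[3.3.1]non-3-ene-2,9-dione | COC1=C(C(=O)c3cccc(O[Si](C)(C)C(C)(C)C)c3)C(=O)[C@@]2(CC=C(C)C)C(C)(C)[C@@H](C/C=C(\C)CCC=C(C)C)C[C@]1(CC=C(C)C)C2=O | intermediate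
40 | (1S,5S,7S)-7-[(2E)-3,7-dimethylocta-2,6-dien-1-yl]-4-hydroxy-3-(3-hydroxybenzoyl)-8,8-dimethyl-1,5-bis(3-methylbut-2-en-1-yl)bicyclo[3.3.1]non-3-ene-2,9-dione (CNP0290731.1) | CC(C)=CCC/C(C)=C/C[C@H]1C[C@]2(CC=C(C)C)C(=O)[C@@](CC=C(C)C)(C(=O)C(C(=O)c3cccc(O)c3)=C2O)C1(C)C | target

**Step count and risks**

Total step count: 21. Longest linear sequence: 17 steps (steps 1–14, 17, 20 and 21, from 1,3-dimethoxybenzene); steps 15–16 and 18–19 make the two side fragments.

The three steps most likely to fail: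

Step 12. The C1 carbanion sits next to the C8 gem-dimethyl group, so metalation may be slow and capture of the allylic bromide may lose out to proton return; C–C bond formation at the bridgehead then stalls. The fallback sets out from 21 and replaces the two-electron alkylation by a radical one. Bridgehead lithiation (LDA, THF, −78 → −40 °C) with 1,2-diiodoethane as a small, fast iodine donor that spares the silyl enol ether should give the C1 bridgehead iodide F1. Tin-mediated radical allylation (allyltributylstannane, AIBN, benzene, 80 °C; Keck allylation) through the bridgehead radical should give the C1-allyl compound F2. Cross-metathesis with 2-methyl-2-butene (second-generation Grubbs catalyst, CH2Cl2, 40 °C) turns allyl into prenyl and gives 23, where the route resumes.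

Step 10. Hydrogen abstraction at the allylic positions of the prenyl group may compete with abstraction at C2, or the enol ether may be degraded by the oxidant; either is a loss of chemoselectivity in the C–H oxidation. The fallback sets out from 19 and uses only two-electron steps. Aqueous HCl in THF hydrolyses the enol ether to the 4,7,9-trione F3. IBX (DMSO, 70 °C) dehydrogenates the only ketone that has both α- and β-hydrogens and gives the C2=C3 enone F4. Alkaline hydrogen peroxide (MeOH, 0 °C) gives the 2,3-epoxy ketone F5. Pd(PPh3)4 (zerovalent palladium) with dppe in toluene at 100 °C isomerises the epoxy ketone to the 2,4,7,9-tetraone F6. O-Methylation with trimethylsilyldiazomethane gives 20, where the route resumes, together with its 2-methoxy regioisomer F7, which is separated, hydrolysed back to F6 and recycled.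

Step 9. Proton exchange may place the enolate on the C6 side, so the second methyl group may be spread over C6 and C8 or over-alkylation may set in; this is a loss of regiocontrol. The fallback sets out from 15 and makes the C8 enolate regiospecifically by conjugate reduction. The kinetic enolate (LDA, THF, −78 °C) is trapped with Eschenmoser's salt to give the C8 Mannich base F8. Iodomethane gives the quaternary ammonium iodide F9 and DBU eliminates trimethylamine to give the 8-methylidene ketone F10. K-Selectride (THF, −78 °C) delivers hydride to the exocyclic CH2 and so forms the potassium enolate 18 without equilibration; iodomethane added to the same flask gives 19, where the route resumes.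

Further compounds
F1 | step 12 | 1-iodo-4-methoxy-8,8-dimethyl-5-(3-methylbut-2-en-1-yl)-3-(trimethylsilyl)-7-(trimethylsilyloxy)bicyclo[3.3.1]nona-3,6-diene-2,9-dione (bridgeheads arranged as in 23) | COC1=C([Si](C)(C)C)C(=O)[C@@]2(I)C(C)(C)C(O[Si](C)(C)C)=C[C@]1(CC=C(C)C)C2=O
F2 | step 12 | 4-methoxy-8,8-dimethyl-5-(3-methylbut-2-en-1-yl)-1-(prop-2-en-1-yl)-3-(trimethylsilyl)-7-(trimethylsilyloxy)bicyclo[3.3.1]nona-3,6-diene-2,9-dione (bridgeheads arranged as in 23) | COC1=C([Si](C)(C)C)C(=O)[C@@]2(CC=C)C(C)(C)C(O[Si](C)(C)C)=C[C@]1(CC=C(C)C)C2=O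
F3 | step 10 | (1S,5S)-8,8-dimethyl-5-(3-methylbut-2-en-1-yl)bicyclo[3.3.1]nonane-4,7,9-trione | O=C1CC[C@H]2C(C)(C)C(=O)C[C@]1(CC=C(C)C)C2=O
F4 | step 10 | (1S,5S)-8,8-dimethyl-5-(3-methylbut-2-en-1-yl)bicyclo[3.3.1]non-2-ene-4,7,9-trione | O=C1C=C[C@H]2C(C)(C)C(=O)C[C@]1(CC=C(C)C)C2=O
F5 | step 10 | 2,3-epoxide of F4 on the ring A face syn to C9 (bridgeheads arranged as in 19) | O=C1[C@@H]3O[C@@H]3[C@H]2C(C)(C)C(=O)C[C@]1(CC=C(C)C)C2=O
F6 | step 10 | 8,8-dimethyl-5-(3-methylbut-2-en-1-yl)bicyclo[3.3.1]nonane-2,4,7,9-tetraone (bridgeheads arranged as in 19) | O=C1CC(=O)[C@H]2C(C)(C)C(=O)C[C@]1(CC=C(C)C)C2=O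
F7 | step 10 | 2-methoxy-8,8-dimethyl-5-(3-methylbut-2-en-1-yl)bicyclo[3.3.1]non-2-ene-4,7,9-trione (regioisomer of 20, bridgeheads arranged as in 19) | COC1=CC(=O)[C@]2(CC=C(C)C)CC(=O)C(C)(C)[C@H]1C2=O
F8 | step 9 | 8-[(dimethylamino)methyl]-4-methoxy-5-(3-methylbut-2-en-1-yl)bicyclo[3.3.1]non-3-ene-7,9-dione (bridgeheads as in 15, C8 epimers) | COC1=CC[C@H]2C(CN(C)C)C(=O)C[C@]1(CC=C(C)C)C2=O
F9 | step 9 | trimethylammonium iodide of F8 | COC1=CC[C@H]2C(C[N+](C)(C)C)C(=O)C[C@]1(CC=C(C)C)C2=O.[I-]
F10 | step 9 | 4-methoxy-8-methylidene-5-(3-methylbut-2-en-1-yl)bicyclo[3.3.1]non-3-ene-7,9-dione (bridgeheads as in 15) | COC1=CC[C@H]2C(=C)C(=O)C[C@]1(CC=C(C)C)C2=O
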